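## Retrosynthetic overview

1. Labels used below: C1 ring B ketone, C2 C–Me, C3 ring C ketone, C4 =CH, C5 =C(iPr), C6 C–O, C7 CH2, C8 CHOH, C9 CHMe, C10 C–O of ring A, C11=C12 (C12 bears CH2OMe), C13, C14; ring A = C10–C14, ring B = C1/C2/C6–C11 (eight-membered), ring C = C2–C6; the ether O bridges C6 and C10.
2. Endgame: the (8S)-carbinol comes from exo-face hydride reduction of the C8 ketone (the C8 oxygen is carried as the epimeric, equatorial silyl ether, which acts as a stereochemical relay), and CH2OMe from Stille coupling on the C12 enol triflate of the C12/C1 β-diketone 23.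
3. Enabling feature: the six-membered ring O–C10–C11–C1–C2–C6 inside the 9-oxabicyclo[3.3.1]nonane is an oxa-Michael/Dieckmann retron (O–C6–C2–C1(=O) is a β-alkoxy acyl unit; C10/C11 are the β/α carbons of a ring A enone with C12 as carbonyl). Ring C (bond C2–C6) is the aldol of a β-keto ester onto the C6 ketone, so everything unravels to the acyclic cis-enedione β-keto ester 20.
4. 20 comes from peracid opening of the trisubstituted furan 19; ring A from aldol condensation of a 1,4-diketone; C8/C9 from an Evans syn-aldol (the only external source of chirality; C2, C6 and C10 are relayed from it in the key step); the furan from Stork enamine alkylation/Paal–Knorr.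
5. Ring order: furan (latent enedione) → ring A → ring C, tetrahydropyran and pyranone rings (and with them ring B) in one operation.

Key step: step 12

Remark: the propanoate α-carbon of 5–19 (later C2) is carried as a mixture of epimers, which is immaterial because it becomes the enolisable β-keto ester carbon of 20; 11, but-3-en-1-ylzinc bromide and tributyl(methoxymethyl)stannane are taken as commercial.

## Route

Step 1
Reactants: 1 methyl 2-methyl-3-oxobutanoate
Product: 2 methyl 4-bromo-2-methyl-3-oxobutanoate
Conditions: Br2 (1.0 equiv), CHCl3, 0 °C → rt, 16 h (HBr left in solution)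
Reagents that add atoms: bromine, BrBr
Why: Acid-mediated bromination of a 2-alkyl acetoacetate, in which the kinetically formed 2-bromide equilibrates under HBr to the 4-bromo ketone; no stereochemical issue arises because C2 stays enolisable.

Step 2
Reactants: 2 methyl 4-bromo-2-methyl-3-oxobutanoate; 3 3-methylbutanal
Product: 6 methyl 2-[4-(propan-2-yl)furan-2-yl]propanoate, via morpholine enamine 4 (not isolated), via keto aldehyde 5 (not isolated)
Conditions: 3, morpholine (1.1 equiv), 4 Å MS, MeCN, 0 °C → rt; then 2, 0 °C → rt; then AcOH/H2O; then TsOH (cat.), toluene, 80 °C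
Reagents that add atoms: none
Why: Stork enamine alkylation by the α-bromo ketone and hydrolysis give the 1,4-keto aldehyde, whose acid-catalysed Paal–Knorr cyclodehydration fixes the furan pattern (the aldehyde carbon becomes the free α-position next to the isopropyl group, the future C6); the weakly basic morpholine enamine is chosen so that C-alkylation outruns proton transfer from the β-keto ester.

Step 3
Reactants: 6 methyl 2-[4-(propan-2-yl)furan-2-yl]propanoate
Product: 8 methyl 2-[5-formyl-4-(propan-2-yl)furan-2-yl]propanoate, via iminium salt 7 (not isolated)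
Conditions: POCl3, DMF, 0 → 40 °C; then aq. NaOAc
Reagents that add atoms: N,N-dimethylformamide, CN(C)C=O; water, O
Why: Vilsmeier–Haack formylation of the electron-rich furan can only go to the single free α-position (future C6), giving the one-carbon handle that becomes C7.

Step 4
Reactants: 8 methyl 2-[5-formyl-4-(propan-2-yl)furan-2-yl]propanoate
Product: 10 methyl 2-[5-(2-oxoethyl)-4-(propan-2-yl)furan-2-yl]propanoate, via enol ether 9 (not isolated)
Conditions: Ph3P(CH2OMe)Cl, KN(SiMe3)2, THF, −78 → 0 °C; then 1 M HCl, THF, 0 °C → rt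
Reagents that add atoms: (methoxymethyl)triphenylphosphonium chloride, COC[P+](c1ccccc1)(c1ccccc1)c1ccccc1.[Cl-]; water, O
Why: Wittig methoxymethylenation and mild hydrolysis of the enol ether homologate the aldehyde to the arylacetaldehyde (C7 now CH2, C8 the aldehyde carbon), which is used crude because it enolises easily.

Step 5
Reactants: 10 methyl 2-[5-(2-oxoethyl)-4-(propan-2-yl)furan-2-yl]propanoate; 11 (4S)-4-benzyl-3-propanoyl-1,3-oxazolidin-2-one
Product: 13 methyl 2-{5-[(2R,3S)-4-[(4S)-4-benzyl-2-oxo-1,3-oxazolidin-3-yl]-2-hydroxy-3-methyl-4-oxobutyl]-4-(propan-2-yl)furan-2-yl}propanoate, via boron enolate 12 (not isolated)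
Conditions: 11, Bu2BOTf, iPr2NEt, CH2Cl2, 0 °C; then 10, −78 → 0 °C; pH 7 buffer, MeOH, 30% H2O2, 0 °C
Reagents that add atoms: none
Why: Evans syn-aldol reaction, in which the Z-boron enolate 12 reacts through a Zimmerman–Traxler chair on the enolate face away from the benzyl group and so sets C9 (methyl, S) and C8 (oxygen, R) syn under auxiliary control; this is the only step that brings in chirality from outside.

Step 6
Reactants: 13 aldol adduct
Product: 14 methyl 2-{5-[(2R,3S)-4-[(4S)-4-benzyl-2-oxo-1,3-oxazolidin-3-yl]-2-[(tert-butyldimethylsilyl)oxy]-3-methyl-4-oxobutyl]-4-(propan-2-yl)furan-2-yl}propanoate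
Conditions: TBSOTf, 2,6-lutidine, CH2Cl2, −78 → 0 °C
Reagents that add atoms: tert-butyldimethylsilyl trifluoromethanesulfonate, CC(C)(C)[Si](C)(C)OS(=O)(=O)C(F)(F)F
Why: Standard silylation of the hindered aldol hydroxyl; the C8 silyl ether is the equatorial relay group of the key step and blocks retro-aldol and lactonisation.

Step 7
Reactants: 14 silyl ether imide
Product: 15 methyl 2-{5-[(2R,3S)-2-[(tert-butyldimethylsilyl)oxy]-4-(ethylsulfanyl)-3-methyl-4-oxobutyl]-4-(propan-2-yl)furan-2-yl}propanoate
Conditions: EtSH, n-BuLi, THF, 0 °C; then aq. NH4Cl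
Reagents that add atoms: ethanethiol, CCS
Why: Lithium ethanethiolate attacks only the activated exocyclic imide carbonyl (transthioesterification of an N-acyl oxazolidinone), releasing the auxiliary and leaving the less electrophilic methyl ester untouched.

Step 8
Reactants: 15 thioester
Product: 16 methyl 2-{5-[(2R,3S)-2-[(tert-butyldimethylsilyl)oxy]-3-methyl-4-oxooct-7-en-1-yl]-4-(propan-2-yl)furan-2-yl}propanoate
Conditions: but-3-en-1-ylzinc bromide, PdCl2(PPh3)2 (5 mol %), toluene/THF, rt
Reagents that add atoms: but-3-en-1-ylzinc bromide, C=CCC[Zn]Br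
Why: Fukuyama coupling (palladium-catalysed ketone synthesis from a thioester and an organozinc reagent) is neutral and tolerates ester, furan and silyl ether, so the α-stereocentre C9 is not epimerised.

Step 9
Reactants: 16 butenyl ketone
Product: 17 methyl 2-{5-[(2R,3S)-2-[(tert-butyldimethylsilyl)oxy]-3-methyl-4,7-dioxooctyl]-4-(propan-2-yl)furan-2-yl}propanoate
Conditions: PdCl2 (10 mol %), CuCl, O2 (1 atm), DMF/H2O (7:1), rt
Reagents that add atoms: water, O
Why: Tsuji–Wacker oxidation converts the terminal alkene into the methyl ketone with Markovnikov selectivity and unveils the 1,4-diketone; the furan has no free α-position and should not be palladated.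

Step 10
Reactants: 17 1,4-diketone
Product: 19 methyl 2-{5-[(2R,3R)-2-[(tert-butyldimethylsilyl)oxy]-3-(3-oxocyclopent-1-en-1-yl)butyl]-4-(propan-2-yl)furan-2-yl}propanoate, via ketol 18 (not isolated)
Conditions: t-BuOK (1.0 equiv), t-BuOH/THF (1:1), 0 °C, 30 min; then AcOH
Reagents that add atoms: none
Why: Base-mediated intramolecular aldol condensation of the 1,4-diketone (5-exo-trig attack of the methyl-ketone enolate on the C10 ketone, then E1cB dehydration) gives the 3-substituted cyclopent-2-enone (ring A), enolisation on the unbranched side being kinetically favoured over the branched C9 side at low temperature and short contact time.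

Step 11
Reactants: 19 furan enone
Product: 20 methyl (4Z,8R,9R)-8-[(tert-butyldimethylsilyl)oxy]-2-methyl-3,6-dioxo-9-(3-oxocyclopent-1-en-1-yl)-5-(propan-2-yl)dec-4-enoate
Conditions: mCPBA (1.05 equiv), NaHCO3, CH2Cl2, 0 °C
Reagents that add atoms: 3-chloroperoxybenzoic acid, OOC(=O)c1cccc(Cl)c1
Why: Peracid oxidation of a 2,5-dialkylfuran (epoxidation, ring opening) gives the cis-enedione, whose Z geometry is inherited from the ring and places the β-keto ester carbon C2 within reach of the C6 ketone; the electron-poor ring A enone does not compete.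

Step 12
Reactants: 20 cis-enedione β-keto ester
Product: 23 8-O-TBS-8-epi-12-de(methoxymethyl)-12-hydroxy-alterbrassicicene C (tetracyclic C12/C1 β-diketone in its C12 enol form; 2R,6R,8R,9S,10R), via ring C aldol 21 (not isolated), via spiro ether 22 (not isolated)
Conditions: t-BuOK (1.05 equiv), THF/t-BuOH (10:1), 0.01 M, −40 → 0 °C; then AcOH
Reagents that add atoms: none
Why: Proposed new method: the β-keto ester enolate adds to the cis-disposed C6 ketone (reversible 5-exo-trig aldol, ring C), the tertiary C6 alkoxide then adds to C10 of the ring A enone (reversible 6-exo-trig oxa-Michael, tetrahydropyran ring O/C6/C7/C8/C9/C10), and the ring A enolate so formed is acylated at C11 by the C1 ester (6-exo-trig Dieckmann closure, pyranone ring O/C10/C11/C1/C2/C6), which completes the eight-membered ring B as the periphery of the two fused six-membered rings, while loss of methoxide and deprotonation to the C12/C1 diketonate make this last step irreversible. The closest known reaction types are the oxa-Michael/Dieckmann annulation of hydroxy esters with α,β-unsaturated carbonyl compounds, the Michael/Dieckmann annulations of the Staunton–Weinreb and Hauser type, and the base-induced aldol closure of furan-derived cis-enediones to 4-hydroxycyclopentenones; new is their union in one domino with a tertiary alkoxide, a β,β-disubstituted enone and a neopentyl ester. Because the aldol and oxa-Michael steps are reversible, all C2/C6/C10 diastereomers interconvert and the outcome is decided in the Dieckmann step (Curtin–Hammett): only the chair–chair 9-oxabicyclo[3.3.1]nonane array with the C8 silyloxy and C9 methyl groups both equatorial is low in energy, the alternative placing the silyloxy group endo over C1 and the methyl group axial, so the C6 configuration is relayed from C8/C9. C2 is fixed by the need for the ester to be cis to the C6 oxygen for six-ring closure (methyl trans to O), and C10 by the one-atom oxygen bridge, which can only span cis-diaxial positions. The step needs the C2 enolate to choose the C6 carbonyl (the only five-membered closure open to it, secured by the Z geometry from the furan) and only one equivalent of base, so that the β-keto ester is the sole site deprotonated and neither silanol elimination nor C9 epimerisation is triggered.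

Step 13
Reactants: 23 enolised β-diketone
Product: 24 C12 enol trifluoromethanesulfonate of 23 (2R,6R,8R,9S,10R)
Conditions: Tf2O, iPr2NEt, CH2Cl2, −78 °C
Reagents that add atoms: trifluoromethanesulfonic anhydride, O=S(=O)(OS(=O)(=O)C(F)(F)F)C(F)(F)F
Why: O-Sulfonylation of the enolised β-diketone should occur at the ring A oxygen on C12, which is flanked by a CH2 group, and not at the C1 oxygen buried next to quaternary C2 inside the bicycle, giving the β-acyl enol triflate.

Step 14
Reactants: 24 enol triflate
Product: 25 8-epi-alterbrassicicene C 8-O-TBS ether (2R,6R,8R,9S,10R)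
Conditions: Bu3SnCH2OMe, Pd2(dba)3 (5 mol %), AsPh3, LiCl, NMP, 60 °C
Reagents that add atoms: tributyl(methoxymethyl)stannane, CCCC[Sn](CCCC)(CCCC)COC
Why: Stille coupling of the electron-poor β-acyl vinyl triflate with an α-alkoxymethylstannane, in which the oxygen-bearing CH2 group transfers in preference to butyl, installs the methoxymethyl group on C12 with the C11=C12 double bond already in place.

Step 15
Reactants: 25 silyl ether
Product: 26 8-epi-alterbrassicicene C (2R,6R,8R,9S,10R)
Conditions: HF·pyridine, THF, 0 °C → rt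
Reagents that add atoms: none
Why: Fluoride-mediated cleavage of the secondary silyl ether; neither ether carbon of the bridge has an acidic β-hydrogen, so no retro-oxa-Michael path exists.

Step 16
Reactants: 26 equatorial alcohol
Product: 27 8-oxo-8-deoxy-alterbrassicicene C (C8 ketone; 2R,6R,9R,10R)
Conditions: Dess–Martin periodinane, NaHCO3, CH2Cl2, rt
Reagents that add atoms: none
Why: Dess–Martin oxidation under buffered, non-basic conditions turns the equatorial alcohol into the C8 ketone without epimerising the adjacent C9 centre.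

Step 17
Reactants: 27 C8 ketone
Product: 28 alterbrassicicene C (2R,6R,8S,9S,10R)
Conditions: NaBH4, MeOH/CH2Cl2 (1:1), −78 °C
Reagents that add atoms: none
Why: Hydride reduction of the saturated C8 ketone, which at −78 °C should be much faster than reduction of the two hindered conjugated ketones C1 and C3, occurs from the open exo face of the 9-oxabicyclo[3.3.1]nonane (the endo face is covered by C1) and therefore gives the axial, endo (8S)-alcohol of the target.

## Compound list

1 | methyl 2-methyl-3-oxobutanoate | COC(=O)C(C)C(C)=O | starting material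
2 | methyl 4-bromo-2-methyl-3-oxobutanoate | COC(=O)C(C)C(=O)CBr | intermediate
3 | 3-methylbutanal | CC(C)CC=O | starting material
4 | 4-[(1E)-3-methylbut-1-en-1-yl]morpholine | CC(C)/C=C/N1CCOCC1 | intermediate
5 | methyl 5-formyl-2,6-dimethyl-3-oxoheptanoate | COC(=O)C(C)C(=O)CC(C=O)C(C)C | intermediate
6 | methyl 2-[4-(propan-2-yl)furan-2-yl]propanoate | COC(=O)C(C)c1cc(C(C)C)co1 | intermediate
7 | N-{[5-(1-methoxy-1-oxopropan-2-yl)-3-(propan-2-yl)furan-2-yl]methylidene}-N-methylmethanaminium dichlorophosphate | COC(=O)C(C)c1cc(C(C)C)c(C=[N+](C)C)o1.[O-]P(=O)(Cl)Cl | intermediate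
8 | methyl 2-[5-formyl-4-(propan-2-yl)furan-2-yl]propanoate | COC(=O)C(C)c1cc(C(C)C)c(C=O)o1 | intermediate
9 | methyl 2-[5-(2-methoxyethenyl)-4-(propan-2-yl)furan-2-yl]propanoate (E/Z mixture) | COC=Cc1oc(C(C)C(=O)OC)cc1C(C)C | intermediate
10 | methyl 2-[5-(2-oxoethyl)-4-(propan-2-yl)furan-2-yl]propanoate | COC(=O)C(C)c1cc(C(C)C)c(CC=O)o1 | intermediate
11 | (4S)-4-benzyl-3-propanoyl-1,3-oxazolidin-2-one | CCC(=O)N1[C@@H](Cc2ccccc2)COC1=O | starting material
12 | (Z)-dibutylboron enolate of 11 | C/C=C(\OB(CCCC)CCCC)N1[C@@H](Cc2ccccc2)COC1=O | intermediate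
13 | methyl 2-{5-[(2R,3S)-4-[(4S)-4-benzyl-2-oxo-1,3-oxazolidin-3-yl]-2-hydroxy-3-methyl-4-oxobutyl]-4-(propan-2-yl)furan-2-yl}propanoate | COC(=O)C(C)c1cc(C(C)C)c(C[C@@H](O)[C@H](C)C(=O)N2[C@@H](Cc3ccccc3)COC2=O)o1 | intermediate
14 | methyl 2-{5-[(2R,3S)-4-[(4S)-4-benzyl-2-oxo-1,3-oxazolidin-3-yl]-2-[(tert-butyldimethylsilyl)oxy]-3-methyl-4-oxobutyl]-4-(propan-2-yl)furan-2-yl}propanoate | COC(=O)C(C)c1cc(C(C)C)c(C[C@@H](O[Si](C)(C)C(C)(C)C)[C@H](C)C(=O)N2[C@@H](Cc3ccccc3)COC2=O)o1 | intermediate
15 | methyl 2-{5-[(2R,3S)-2-[(tert-butyldimethylsilyl)oxy]-4-(ethylsulfanyl)-3-methyl-4-oxobutyl]-4-(propan-2-yl)furan-2-yl}propanoate | COC(=O)C(C)c1cc(C(C)C)c(C[C@@H](O[Si](C)(C)C(C)(C)C)[C@H](C)C(=O)SCC)o1 | intermediate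
16 | methyl 2-{5-[(2R,3S)-2-[(tert-butyldimethylsilyl)oxy]-3-methyl-4-oxooct-7-en-1-yl]-4-(propan-2-yl)furan-2-yl}propanoate | COC(=O)C(C)c1cc(C(C)C)c(C[C@@H](O[Si](C)(C)C(C)(C)C)[C@H](C)C(=O)CCC=C)o1 | intermediate
17 | methyl 2-{5-[(2R,3S)-2-[(tert-butyldimethylsilyl)oxy]-3-methyl-4,7-dioxooctyl]-4-(propan-2-yl)furan-2-yl}propanoate | COC(=O)C(C)c1cc(C(C)C)c(C[C@@H](O[Si](C)(C)C(C)(C)C)[C@H](C)C(=O)CCC(C)=O)o1 | intermediate
18 | methyl 2-{5-[(2R,3S)-2-[(tert-butyldimethylsilyl)oxy]-3-(1-hydroxy-3-oxocyclopentyl)butyl]-4-(propan-2-yl)furan-2-yl}propanoate | COC(=O)C(C)c1cc(C(C)C)c(C[C@@H](O[Si](C)(C)C(C)(C)C)[C@H](C)C2(O)CC(=O)CC2)o1 | intermediate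
19 | methyl 2-{5-[(2R,3R)-2-[(tert-butyldimethylsilyl)oxy]-3-(3-oxocyclopent-1-en-1-yl)butyl]-4-(propan-2-yl)furan-2-yl}propanoate | COC(=O)C(C)c1cc(C(C)C)c(C[C@@H](O[Si](C)(C)C(C)(C)C)[C@H](C)C2=CC(=O)CC2)o1 | intermediate
20 | methyl (4Z,8R,9R)-8-[(tert-butyldimethylsilyl)oxy]-2-methyl-3,6-dioxo-9-(3-oxocyclopent-1-en-1-yl)-5-(propan-2-yl)dec-4-enoate | COC(=O)C(C)C(=O)/C=C(/C(C)C)C(=O)C[C@@H](O[Si](C)(C)C(C)(C)C)[C@H](C)C1=CC(=O)CC1 | intermediate
21 | methyl (1R,2R)-2-{(2R,3R)-2-[(tert-butyldimethylsilyl)oxy]-3-(3-oxocyclopent-1-en-1-yl)butyl}-2-hydroxy-1-methyl-5-oxo-3-(propan-2-yl)cyclopent-3-ene-1-carboxylate | COC(=O)[C@@]1(C)C(=O)C=C(C(C)C)[C@]1(O)C[C@@H](O[Si](C)(C)C(C)(C)C)[C@H](C)C2=CC(=O)CC2 | intermediate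
22 | spiro keto ester (2R,6R,8R,9S,10S): ring C cyclopentenone (methyl and CO2Me on C2) spiro-joined at C6 to the tetrahydropyran O/C6/C7/C8/C9/C10 (8-OTBS, 9-Me), which is spiro-joined at C10 to a cyclopentan-3-one (ring A, C12=O) | COC(=O)[C@@]1(C)C(=O)C=C(C(C)C)[C@]12C[C@@H](O[Si](C)(C)C(C)(C)C)[C@H](C)[C@@]3(CCC(=O)C3)O2 | intermediate
23 | 8-O-TBS-8-epi-12-de(methoxymethyl)-12-hydroxy-alterbrassicicene C (C12/C1 β-diketone, C12 enol form; 2R,6R,8R,9S,10R) | OC1=C2C(=O)[C@@]3(C)C(=O)C=C(C(C)C)[C@]34C[C@@H](O[Si](C)(C)C(C)(C)C)[C@H](C)[C@@]2(CC1)O4 | intermediate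
24 | C12 enol trifluoromethanesulfonate of 23 (2R,6R,8R,9S,10R) | O=S(=O)(OC1=C2C(=O)[C@@]3(C)C(=O)C=C(C(C)C)[C@]34C[C@@H](O[Si](C)(C)C(C)(C)C)[C@H](C)[C@@]2(CC1)O4)C(F)(F)F | intermediate
25 | 8-epi-alterbrassicicene C 8-O-TBS ether (2R,6R,8R,9S,10R) | COCC1=C2C(=O)[C@@]3(C)C(=O)C=C(C(C)C)[C@]34C[C@@H](O[Si](C)(C)C(C)(C)C)[C@H](C)[C@@]2(CC1)O4 | intermediate
26 | 8-epi-alterbrassicicene C (2R,6R,8R,9S,10R) | COCC1=C2C(=O)[C@@]3(C)C(=O)C=C(C(C)C)[C@]34C[C@@H](O)[C@H](C)[C@@]2(CC1)O4 | intermediate
27 | 8-oxo-8-deoxy-alterbrassicicene C (2R,6R,9R,10R) | COCC1=C2C(=O)[C@@]3(C)C(=O)C=C(C(C)C)[C@]34CC(=O)[C@H](C)[C@@]2(CC1)O4 | intermediate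
28 | alterbrassicicene C (2R,6R,8S,9S,10R) | COCC1=C2C(=O)[C@@]3(C)C(=O)C=C(C(C)C)[C@]34C[C@H](O)[C@H](C)[C@@]2(CC1)O4 | target

## Step count and risks

Total steps: 17. Longest linear sequence: 17 steps (1 → 28).

Step 12 (proposed new method). The reversible aldol/oxa-Michael manifold may not be funnelled by the final acylation: Claisen attack on the neopentyl ester may be slow, the silyloxy group may be lost by β-elimination from the open-chain ketone, or the facial relay from C8/C9 may be weaker than predicted. The fallback sets out from 20 and uses only known reactions in two pots. Catalytic DBU in MeCN (0 °C → rt) would run the aldol closure of the cis-enedione and the thermodynamically controlled intramolecular oxa-Michael addition only, and the spiro keto ester 22 would be isolated and purified as its diequatorial isomer. A separate classical Dieckmann condensation (NaH, catalytic MeOH, THF, 0 → 40 °C, or LiN(SiMe3)2) would then close C1–C11 and come back to the route at 23. This path passes only through listed compounds and adds no new one (F0).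

Step 10. Enolisation of the C10 ketone on its branched side may epimerise C9 or expel the C8 silyloxy group (E1cB) before or after ring closure. The fallback sets out from 16 and avoids enolate chemistry. Addition of CH2=CHMgBr/CeCl3 (THF, −78 °C, ketone-selective over the ester) should give the tertiary allylic alcohol F1. Ring-closing metathesis with the second-generation Grubbs catalyst (CH2Cl2, 40 °C) should give the cyclopentenol F2. Oxidative 1,3-transposition of this tertiary allylic alcohol (IBX, DMSO, 55 °C; Babler–Dauben type) would come back to the route at 19.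

Step 14. Transmetalation of the sp3 stannane may be slow, allowing butyl transfer or protodetriflation of the hindered triflate. The fallback sets out from 24: Stille coupling with the more reactive (tributylstannyl)methanol (Pd(PPh3)4, LiCl, dioxane, 90 °C) should give the allylic alcohol F3, and O-methylation with Me3OBF4 and 1,8-bis(dimethylamino)naphthalene in CH2Cl2 would come back to the route at 25.

## Further compounds

F0 | step 12 | none | none
F1 | step 10 | methyl 2-{5-[(2R,3S)-2-[(tert-butyldimethylsilyl)oxy]-4-ethenyl-4-hydroxy-3-methyloct-7-en-1-yl]-4-(propan-2-yl)furan-2-yl}propanoate | COC(=O)C(C)c1cc(C(C)C)c(C[C@@H](O[Si](C)(C)C(C)(C)C)[C@H](C)C(O)(C=C)CCC=C)o1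
F2 | step 10 | methyl 2-{5-[(2R,3S)-2-[(tert-butyldimethylsilyl)oxy]-3-(1-hydroxycyclopent-2-en-1-yl)butyl]-4-(propan-2-yl)furan-2-yl}propanoate | COC(=O)C(C)c1cc(C(C)C)c(C[C@@H](O[Si](C)(C)C(C)(C)C)[C@H](C)C2(O)C=CCC2)o1
F3 | step 14 | 8-O-TBS-8-epi-O-demethyl-alterbrassicicene C (C12 hydroxymethyl compound; 2R,6R,8R,9S,10R) | OCC1=C2C(=O)[C@@]3(C)C(=O)C=C(C(C)C)[C@]34C[C@@H](O[Si](C)(C)C(C)(C)C)[C@H](C)[C@@]2(CC1)O4
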